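**Plan**
Numbering: the ten-membered ring is C1–C10. C6 = CH–O-angelate, C7 = CH bearing C11 (CMe2OH), C8 and C9 = CH2, C10 = CHMe, C1–C3 = CH2, C4 = C(Me)OH, C5 = CHOH.
Enabling feature: O4 and O5 are cis on the ring (4R,5S), which is what syn addition to a Z-C4=C5 alkene in this ring gives. C3, the ring neighbour of C4, is a bare CH2. C4 can therefore be an alkenyl iodide carbon and C3 a primary alkylborane carbon.
Cuts, in retrosynthetic order: C4–O and C5–O (dihydroxylation), O6–acyl (esterification), C3–C4 (ring opening to Z-alkenyl iodide plus terminal alkene), C2=C3 (methylenation), C5–C6 (propynyl addition), C6–C7 (vinyl opening of the C7/C11 epoxide).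
Forward: the chain grows linearly on (R)-citronellal, which supplies C1, C2, C7–C11 and three methyl groups. A temporary O6/O11 dioxane is made first, the only carbocycle closes in step 11, and the ester and diol follow.
Stereochemistry: C10 comes from citronellal, C7 from Shi epoxidation plus SN2 inversion, and C6 from Felkin–Anh addition. The Z geometry comes from trans-hydroalumination/iodination, and C4/C5 from syn dihydroxylation on the outer face of the cis-cyclodecene.

Key step: step 11

Remark: the CIP letters of C6, C7 and C10 differ between some intermediates only because substituent ranks change; no centre is inverted after it has been set.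
Assumption: commercial (R)-citronellal is taken to be enantiomerically pure enough that C10 needs no upgrading.

Step 1
Reactants: 1 (R)-citronellal
Product: 2 (6R)-8,8-dimethoxy-2,6-dimethyloct-2-ene
Conditions: HC(OMe)3, p-TsOH·H2O (cat.), MeOH, 0 °C → rt
Reagents that add atoms: trimethyl orthoformate, COC(OC)OC
Why: Acid-catalysed acetalisation with an orthoester as methanol source and water scavenger is quick enough under mild acid to outrun the carbonyl-ene cyclisation of citronellal, and it masks the future C2 against peroxymonosulfate, organometallic reagents and ozone while C10 stays untouched.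

Step 2
Reactants: 2 (6R)-8,8-dimethoxy-2,6-dimethyloct-2-ene
Product: 3 (3R)-3-[(3R)-5,5-dimethoxy-3-methylpentyl]-2,2-dimethyloxirane
Conditions: D-fructose-derived Shi ketone (30 mol %), KHSO5 (as 2KHSO5·KHSO4·K2SO4), K2CO3, Bu4NHSO4 (cat.), MeCN–CH2(OMe)2, aq. Na2B4O7 buffer, 0 °C
Reagents that add atoms: potassium peroxymonosulfate KHSO5, [K+].[O-]S(=O)(=O)OO
Why: Shi asymmetric epoxidation: the dioxirane generated from the D-fructose-derived ketone transfers oxygen to the only alkene through a spiro transition state, which for alkenes of the type RCH=CMe2 should give the (7R)-epoxide under reagent control, independent of the remote C10 centre, and the basic buffer leaves the acetal alone.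

Step 3
Reactants: 3 (3R)-3-[(3R)-5,5-dimethoxy-3-methylpentyl]-2,2-dimethyloxirane; 4 vinylmagnesium bromide
Product: 5 (3R,6R)-3-ethenyl-8,8-dimethoxy-2,6-dimethyloctan-2-ol
Conditions: CH2=CHMgBr (3 equiv), CuI (20 mol %), THF, −30 → 0 °C
Reagents that add atoms: vinylmagnesium bromide, C=C[Mg]Br
Why: Copper-catalysed Grignard opening of an epoxide is an anti SN2 process at the less substituted carbon, so the vinyl group enters at C7 with inversion, which forms the C6–C7 bond, releases the C11 tertiary alcohol and sets C7 as in the target.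

Step 4
Reactants: 5 (3R,6R)-3-ethenyl-8,8-dimethoxy-2,6-dimethyloctan-2-ol
Product: 6 {[(3R,6R)-3-ethenyl-8,8-dimethoxy-2,6-dimethyloctan-2-yl]oxy}triethylsilane
Conditions: Et3SiCl, imidazole, DMAP (cat.), DMF, 40 °C
Reagents that add atoms: chlorotriethylsilane, CC[Si](Cl)(CC)CC
Why: Routine silylation of a dimethylcarbinol; the silyl ether takes away the chelating β-hydroxy group before the carbonyl addition of step 6, and the chloride/imidazole protocol is preferred because silyl triflates would activate the dimethyl acetal.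

Step 5
Reactants: 6 {[(3R,6R)-3-ethenyl-8,8-dimethoxy-2,6-dimethyloctan-2-yl]oxy}triethylsilane
Product: 8 (2S,5R)-7,7-dimethoxy-5-methyl-2-[2-(triethylsilyloxy)propan-2-yl]heptanal, via secondary ozonide 7 (not isolated)
Conditions: O3, CH2Cl2, −78 °C (stopped at the end point); then PPh3, −78 °C → rt
Reagents that add atoms: ozone, [O-][O+]=O
Why: Ozonolysis with reductive work-up cleaves the only C=C bond, losing the terminal CH2 as formaldehyde and leaving C6 as the aldehyde; the alkene consumes ozone far faster than the acetal C–H bond, and the neutral conditions should not epimerise the hindered α-centre C7.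

Step 6
Reactants: 8 (2S,5R)-7,7-dimethoxy-5-methyl-2-[2-(triethylsilyloxy)propan-2-yl]heptanal; 9 prop-1-ynylmagnesium bromide
Product: 10 (4R,5R,8R)-10,10-dimethoxy-8-methyl-5-[2-(triethylsilyloxy)propan-2-yl]dec-2-yn-4-ol
Conditions: CH3C≡CMgBr, THF, −78 °C
Reagents that add atoms: prop-1-ynylmagnesium bromide, CC#C[Mg]Br
Why: Felkin–Anh-controlled 1,2-addition of an alkynyl Grignard reagent: with the bulky CMe2OSiEt3 group perpendicular to the carbonyl plane and chelation shut off by silicon, the nucleophile should approach past H7 and set C6 with O6 and C8 syn along the C11–C7–C6–C5 backbone, which is the target relationship.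

Step 7
Reactants: 10 (4R,5R,8R)-10,10-dimethoxy-8-methyl-5-[2-(triethylsilyloxy)propan-2-yl]dec-2-yn-4-ol
Product: 12 (2Z,4R,5R,8R)-2-iodo-10,10-dimethoxy-8-methyl-5-[2-(triethylsilyloxy)propan-2-yl]dec-2-en-4-ol, via cyclic sodium alkenylalanate 11 (not isolated)
Conditions: NaAlH2(OCH2CH2OMe)2, THF, 0 °C → rt; then I2, THF, −78 → 0 °C
Reagents that add atoms: iodine, II
Why: Hydroxyl-directed trans-hydroalumination of a propargylic alcohol followed by iodinolysis: hydride is delivered to C5 and aluminium ends on C4 inside a five-membered oxa-aluminacycle, so exchange of aluminium for iodine with retention puts iodine cis to C6 and should give the Z-alkenyl iodide as a single regio- and stereoisomer.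

Step 8
Reactants: 12 (2Z,4R,5R,8R)-2-iodo-10,10-dimethoxy-8-methyl-5-[2-(triethylsilyloxy)propan-2-yl]dec-2-en-4-ol
Product: 13 (3R,6R,7R,8Z)-7-hydroxy-6-(2-hydroxypropan-2-yl)-9-iodo-3-methyldec-8-enal
Conditions: 1 M aq. HCl–THF (1:4), 0 °C → rt
Reagents that add atoms: water, O
Why: Dilute aqueous acid hydrolyses both acid-labile groups in one operation, the dimethyl acetal to the C2 aldehyde and the triethylsilyl ether to the C11 alcohol, under conditions too mild to ionise the secondary allylic alcohol or to touch the alkenyl iodide.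

Step 9
Reactants: 13 (3R,6R,7R,8Z)-7-hydroxy-6-(2-hydroxypropan-2-yl)-9-iodo-3-methyldec-8-enal; 14 methyltriphenylphosphonium bromide
Product: 15 (3R,4R,5Z)-6-iodo-2-methyl-3-[(3R)-3-methylhex-5-en-1-yl]hept-5-ene-2,4-diol
Conditions: Ph3PCH3Br (4.0 equiv), n-BuLi (3.8 equiv), THF, 0 °C; then 13, −78 → 0 °C
Reagents that add atoms: methyltriphenylphosphonium bromide, C[P+](c1ccccc1)(c1ccccc1)c1ccccc1.[Br-]
Why: Wittig methylenation with an excess of the non-stabilised ylide, as used for lactols and hydroxy aldehydes, turns C2 into the terminal C2=C3 alkene; a slight deficit of n-BuLi and low temperature guard against iodine–lithium exchange and dehydroiodination.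

Step 10
Reactants: 15 (3R,4R,5Z)-6-iodo-2-methyl-3-[(3R)-3-methylhex-5-en-1-yl]hept-5-ene-2,4-diol
Product: 16 (5R,6R)-6-[(1Z)-2-iodoprop-1-en-1-yl]-2,2,4,4-tetramethyl-5-[(3R)-3-methylhex-5-en-1-yl]-1,3-dioxane
Conditions: 2-methoxypropene, PPTS (cat.), CH2Cl2, 0 °C → rt
Reagents that add atoms: 2-methoxypropene, C=C(C)OC
Why: Acid-catalysed ketalisation with an enol ether closes the six-membered O6/O11 acetonide even at the tertiary alcohol, removes both acidic protons ahead of the hydroboration and, as a cis-5,6-disubstituted 1,3-dioxane, holds C5 and C8 gauche to each other.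

Step 11
Reactants: 16 (5R,6R)-6-[(1Z)-2-iodoprop-1-en-1-yl]-2,2,4,4-tetramethyl-5-[(3R)-3-methylhex-5-en-1-yl]-1,3-dioxane
Product: 18 (Z)-cyclodec-4-ene 6,11-acetonide (6S,7R,10S; cis-fused cyclodeca[d][1,3]dioxine bearing methyl groups on C4 and C10), via B-alkyl-9-borabicyclo[3.3.1]nonane 17 (not isolated)
Conditions: 9-BBN-H (1.5 equiv), THF, rt; then syringe-pump addition over 12 h to Pd(dppf)Cl2 (20 mol %), AsPh3 (40 mol %), Cs2CO3 (3 equiv), DMF–THF–H2O, 50 °C, final ca. 1 mM
Reagents that add atoms: none
Why: 9-BBN-H adds only to the monosubstituted C2=C3 alkene, the trisubstituted iodoalkene being far slower, and for steric reasons it puts boron on the terminal carbon C3. Zerovalent palladium generated from Pd(dppf)Cl2 then inserts into the C4–I bond, the base-activated borane passes C3 to the divalent alkenylpalladium centre, and reductive elimination makes the C3–C4 bond, which is an intramolecular B-alkyl Suzuki–Miyaura coupling, a known route to macrocycles and medium rings. The ten-membered carbocycle closes by C(sp3)–C(sp2) reductive elimination from an eleven-membered palladacycle with extrusion of the metal. No stereocentre is created; the element to be preserved is the alkene geometry, and since both events at the alkenyl carbon proceed with retention the ring alkene should be cis, with C6, C7 and C10 as spectators. The step needs ring closure to beat oligomerisation, β-hydride elimination and protodeboronation, which is served by the Z-iodide and the cis-dioxane pointing the two termini at each other, by slow addition that keeps the borane dilute, and by the wide-bite-angle dppf ligand together with AsPh3, which hasten reductive elimination. At this ring size the cis-cycloalkene is also the more stable geometric isomer, so the closure pays the smaller strain penalty.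

Step 12
Reactants: 18 (Z)-cyclodec-4-ene 6,11-acetonide
Product: 19 (1S,2Z,7S,10R)-10-(2-hydroxypropan-2-yl)-3,7-dimethylcyclodec-2-en-1-ol
Conditions: AcOH–THF–H2O (3:1:1), rt → 40 °C
Reagents that add atoms: none
Why: Mild acid hydrolysis of a ketal; the 2,2,4,4-tetramethyl-1,3-dioxane carries a syn-diaxial methyl pair and should therefore open readily, before the allylic C6–O bond can ionise.

Step 13
Reactants: 19 (1S,2Z,7S,10R)-10-(2-hydroxypropan-2-yl)-3,7-dimethylcyclodec-2-en-1-ol; 20 angelic acid [(2Z)-2-methylbut-2-enoic acid]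
Product: 22 (1S,2Z,7S,10R)-10-(2-hydroxypropan-2-yl)-3,7-dimethylcyclodec-2-en-1-yl (2Z)-2-methylbut-2-enoate, via angelic 2,4,6-trichlorobenzoic anhydride 21 (not isolated)
Conditions: 20, 2,4,6-Cl3C6H2COCl, Et3N, toluene, rt; then 19, 80 °C (no DMAP)
Reagents that add atoms: angelic acid, C/C=C(/C)C(=O)O
Why: Yamaguchi-type mixed-anhydride esterification run without a nucleophilic catalyst acylates only the secondary O6, the tertiary O11 being too hindered, and avoids the addition–elimination path that would isomerise the angelate to the tiglate.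

Step 14
Reactants: 22 (1S,2Z,7S,10R)-10-(2-hydroxypropan-2-yl)-3,7-dimethylcyclodec-2-en-1-yl (2Z)-2-methylbut-2-enoate
Product: 23 (1R,2S,3R,7S,10R)-2,3-dihydroxy-10-(2-hydroxypropan-2-yl)-3,7-dimethylcyclodecyl (2Z)-2-methylbut-2-enoate (CNP0130723.1; 4R,5S,6R,7R,10S in the ring numbering)
Conditions: OsO4 (5 mol %), NMO, acetone–H2O, 0 °C → rt; neutral work-up (aq. Na2SO3)
Reagents that add atoms: osmium tetroxide, O=[Os](=O)(=O)=O; N-methylmorpholine N-oxide, C[N+]1([O-])CCOCC1; water, O
Why: Upjohn dihydroxylation: the concerted syn addition of OsO4 to the Z alkene fixes C4 and C5 relative to each other, allylic 1,3-strain with C3 keeps H6 in the alkene plane so that C7 and the ring span cover one face and the oxidant should enter from the open outer face on which O6 lies, giving 4R,5S, while the electron-poor, hindered angelate alkene reacts much more slowly.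

**Compound list**
1 | (R)-citronellal, (3R)-3,7-dimethyloct-6-enal | CC(C)=CCC[C@@H](C)CC=O | starting material
2 | (6R)-8,8-dimethoxy-2,6-dimethyloct-2-ene | COC(OC)C[C@H](C)CCC=C(C)C | intermediate
3 | (3R)-3-[(3R)-5,5-dimethoxy-3-methylpentyl]-2,2-dimethyloxirane | COC(OC)C[C@H](C)CC[C@H]1OC1(C)C | intermediate
4 | vinylmagnesium bromide | C=C[Mg]Br | starting material
5 | (3R,6R)-3-ethenyl-8,8-dimethoxy-2,6-dimethyloctan-2-ol | COC(OC)C[C@H](C)CC[C@H](C=C)C(C)(C)O | intermediate
6 | {[(3R,6R)-3-ethenyl-8,8-dimethoxy-2,6-dimethyloctan-2-yl]oxy}triethylsilane | COC(OC)C[C@H](C)CC[C@H](C=C)C(C)(C)O[Si](CC)(CC)CC | intermediate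
7 | secondary ozonide of 6 (1,2,4-trioxolan-3-yl group on C7, epimers at the ring carbon) | COC(OC)C[C@H](C)CC[C@H](C1OCOO1)C(C)(C)O[Si](CC)(CC)CC | intermediate
8 | (2S,5R)-7,7-dimethoxy-5-methyl-2-[2-(triethylsilyloxy)propan-2-yl]heptanal | COC(OC)C[C@H](C)CC[C@H](C=O)C(C)(C)O[Si](CC)(CC)CC | intermediate
9 | prop-1-ynylmagnesium bromide | CC#C[Mg]Br | starting material
10 | (4R,5R,8R)-10,10-dimethoxy-8-methyl-5-[2-(triethylsilyloxy)propan-2-yl]dec-2-yn-4-ol | COC(OC)C[C@H](C)CC[C@H]([C@@H](O)C#CC)C(C)(C)O[Si](CC)(CC)CC | intermediate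
11 | cyclic sodium alkenylalanate (five-membered ring Al–O6–C6–C5=C4, two 2-methoxyethoxy groups on Al) | COC(OC)C[C@H](C)CC[C@H]([C@@H]1C=C(C)[Al-](OCCOC)(OCCOC)O1)C(C)(C)O[Si](CC)(CC)CC.[Na+] | intermediate
12 | (2Z,4R,5R,8R)-2-iodo-10,10-dimethoxy-8-methyl-5-[2-(triethylsilyloxy)propan-2-yl]dec-2-en-4-ol | COC(OC)C[C@H](C)CC[C@H]([C@@H](O)/C=C(/C)I)C(C)(C)O[Si](CC)(CC)CC | intermediate
13 | (3R,6R,7R,8Z)-7-hydroxy-6-(2-hydroxypropan-2-yl)-9-iodo-3-methyldec-8-enal | O=CC[C@H](C)CC[C@H]([C@@H](O)/C=C(/C)I)C(C)(C)O | intermediate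
14 | methyltriphenylphosphonium bromide | C[P+](c1ccccc1)(c1ccccc1)c1ccccc1.[Br-] | starting material
15 | (3R,4R,5Z)-6-iodo-2-methyl-3-[(3R)-3-methylhex-5-en-1-yl]hept-5-ene-2,4-diol | C=CC[C@H](C)CC[C@H]([C@@H](O)/C=C(/C)I)C(C)(C)O | intermediate
16 | (5R,6R)-6-[(1Z)-2-iodoprop-1-en-1-yl]-2,2,4,4-tetramethyl-5-[(3R)-3-methylhex-5-en-1-yl]-1,3-dioxane | C=CC[C@H](C)CC[C@H]1C(C)(C)OC(C)(C)O[C@H]1/C=C(/C)I | intermediate
17 | B-alkyl-9-borabicyclo[3.3.1]nonane from 16 (boron on C3) | C1CCC2CCCC1B2CCC[C@H](C)CC[C@H]1C(C)(C)OC(C)(C)O[C@H]1/C=C(/C)I | intermediate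
18 | (Z)-cyclodec-4-ene 6,11-acetonide (6S,7R,10S), cis-fused hexamethyl-octahydrocyclodeca[d][1,3]dioxine | CC1(C)O[C@@H]2[C@H](C(C)(C)O1)CC[C@@H](C)CCC/C(C)=C\2 | intermediate
19 | (1S,2Z,7S,10R)-10-(2-hydroxypropan-2-yl)-3,7-dimethylcyclodec-2-en-1-ol | O[C@@H]1[C@H](C(C)(C)O)CC[C@@H](C)CCC/C(C)=C\1 | intermediate
20 | angelic acid, (2Z)-2-methylbut-2-enoic acid | C/C=C(/C)C(=O)O | starting material
21 | angelic 2,4,6-trichlorobenzoic anhydride | C/C=C(/C)C(=O)OC(=O)c1c(Cl)cc(Cl)cc1Cl | intermediate
22 | (1S,2Z,7S,10R)-10-(2-hydroxypropan-2-yl)-3,7-dimethylcyclodec-2-en-1-yl (2Z)-2-methylbut-2-enoate | C/C=C(/C)C(=O)O[C@@H]1[C@H](C(C)(C)O)CC[C@@H](C)CCC/C(C)=C\1 | intermediate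
23 | (1R,2S,3R,7S,10R)-2,3-dihydroxy-10-(2-hydroxypropan-2-yl)-3,7-dimethylcyclodecyl (2Z)-2-methylbut-2-enoate | C/C=C(/C)C(=O)O[C@@H]1[C@H](C(C)(C)O)CC[C@@H](C)CCC[C@@](C)(O)[C@H]1O | target

**Step count and risks**

Total step count: 14. Longest linear sequence: 14 (from 1 to 23).

Steps most likely to fail:

Step 11 (ring closure). Intermolecular coupling to oligomers, protodeboronation or reduction of the C–I bond may outpace closure of the strained ten-membered ring.
- The fallback keeps the C3–C4 closure but changes the metal.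
- It sets out from 16, which is hydroborated to 17 as before. The borane is then oxidised with NaBO3·4H2O to the primary alcohol F1.
- Appel iodination (I2, PPh3, imidazole) converts this into the primary iodide F2.
- Activated Zn dust in THF at 35 °C inserts into the alkyl C–I bond only and gives the alkylzinc iodide F3.
- Slow addition of this reagent to Pd(dppf)Cl2 in THF–NMP at 40 °C closes the ring by an intramolecular Negishi coupling. This coupling needs neither base nor water and transmetallates faster.
- The fallback comes back to the route at 18.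

Step 14 (final dihydroxylation). The risks are poor facial selectivity on the flexible ring, competing oxidation of the angelate alkene, and O6-to-O5 acyl shift during work-up.
- The fallback sets out from 19 and oxidises before the ester is present.
- Stoichiometric OsO4·TMEDA (CH2Cl2, −78 °C; then aq. Na2SO3) is steered by a hydrogen bond from the free O6–H to the face on which O6 lies. It gives the tetraol F4.
- Exhaustive ketalisation (2,2-dimethoxypropane, camphorsulfonic acid) can pair the four hydroxyl groups only as 4,5 and 6,11, giving the bis-acetonide F5.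
- The more strained tetramethyl-1,3-dioxane is hydrolysed selectively (AcOH–H2O, 0 °C) to the 4,5-acetonide 6,11-diol F6.
- Angeloylation as in step 13 gives the 4,5-acetonide 6-angelate F7.
- Warm aqueous AcOH removes the last ketal, and the fallback comes back to the route at 23.

Step 3 (epoxide opening). Attack at the hindered C7 may be sluggish. That would leave time for magnesium-halide-promoted rearrangement of the epoxide to a ketone or for bromohydrin formation.
- The fallback sets out from 3 and uses a slim sp nucleophile without any Lewis acid.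
- LiC≡CH·H2NCH2CH2NH2 in DMSO (rt → 45 °C) opens C7 with inversion to the homopropargylic alcohol F8.
- Semihydrogenation (H2, Pd/CaCO3 poisoned with Pb(OAc)2, quinoline) brings the fallback back to the route at 5.

**Further compounds**
F1 | step 11 | primary alcohol, (4R)-6-{(5R,6R)-6-[(1Z)-2-iodoprop-1-en-1-yl]-2,2,4,4-tetramethyl-1,3-dioxan-5-yl}-4-methylhexan-1-ol | OCCC[C@H](C)CC[C@H]1C(C)(C)OC(C)(C)O[C@H]1/C=C(/C)I
F2 | step 11 | primary iodide, (5R,6R)-5-[(3R)-6-iodo-3-methylhexyl]-6-[(1Z)-2-iodoprop-1-en-1-yl]-2,2,4,4-tetramethyl-1,3-dioxane | ICCC[C@H](C)CC[C@H]1C(C)(C)OC(C)(C)O[C@H]1/C=C(/C)I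
F3 | step 11 | alkylzinc iodide (zinc on C3) derived from F2 | I[Zn]CCC[C@H](C)CC[C@H]1C(C)(C)OC(C)(C)O[C@H]1/C=C(/C)I
F4 | step 14 | tetraol (4R,5S,6R,7R,10S), the target without the angeloyl group | O[C@@H]1[C@H](C(C)(C)O)CC[C@@H](C)CCC[C@@](C)(O)[C@H]1O
F5 | step 14 | 4,5:6,11-bis-acetonide of F4 | CC1(C)O[C@@H]2[C@H](C(C)(C)O1)CC[C@@H](C)CCC[C@@]1(C)OC(C)(C)O[C@H]12
F6 | step 14 | 4,5-acetonide 6,11-diol | O[C@@H]1[C@H](C(C)(C)O)CC[C@@H](C)CCC[C@@]2(C)OC(C)(C)O[C@H]21
F7 | step 14 | 4,5-acetonide 6-angelate | C/C=C(/C)C(=O)O[C@@H]1[C@H](C(C)(C)O)CC[C@@H](C)CCC[C@@]2(C)OC(C)(C)O[C@H]21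
F8 | step 3 | homopropargylic alcohol, (3R,6R)-3-ethynyl-8,8-dimethoxy-2,6-dimethyloctan-2-ol | COC(OC)C[C@H](C)CC[C@H](C#C)C(C)(C)O
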